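**Retrosynthetic overview**

1. The target is the O8 4-hydroxybenzoate of a trans-fused hydroazulene (H1 β, H5 α) with a 3β,4β-epoxide; ester, epoxide and the C3=C4 alkene are late events that start from a C3 ketone.
2. Feature used: the C7/C8/C10 stereotriad lies wholly on the seven-membered ring (C1, C5 to C10) and can be set on an open chain, while C1 and C5 and the rest of the five-membered ring (C2 to C4) carry no centre that must exist before cyclisation, so C1 can begin as an alkyne carbon and C5 as the central allene carbon.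
3. Key disconnection: a rhodium-catalysed allenic Pauson–Khand reaction of an acyclic allene-yne forms C1–C5, C2–C3 and C3–C4 and closes the seven- and the five-membered ring in one step.
4. After the bicyclisation H5 and H1 are installed one at a time by hydroxyl-directed hydrogenation (O8–H for C5=C6, then O10–H for C1=C2), C15 is added at C4 of the intermediate enone, and the ketone is turned into the C3=C4 alkene.
5. The allene-yne comes from (S)-2-methylglycidol (C10), an oxazolidinone syn-aldol (C7/C8) and ethynyl Grignard addition followed by propargylic diazene fragmentation (C4 to C6).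

Key step: step 13

Remarks on the chemistry:
- Guaiane numbering is used throughout (C14 on C10, C15 on C4); β is the face that carries the C7 isopropyl group, so in the target H1, O10 and the epoxide oxygen are β and H5, O8 and C14 are α.
- (S)-2-Methylglycidol is assumed to be bought as the single enantiomer; no bond to its quaternary carbon (the future C10) is broken.
- Centres that later become sp2 (the carbinol carbon of the propargylic alcohols, and C4 after methylation) are carried as epimer mixtures and drawn without a descriptor.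

**Route**

Step 1
Reactants: 1 (S)-2-methylglycidol; 2 vinylmagnesium bromide
Product: 3 (R)-2-methylpent-4-ene-1,2-diol
Conditions: 2 (3 equiv), CuI (10 mol %), THF, −30 to 0 °C; aq. NH4Cl
Reagents that add atoms: none
Why: Copper-catalysed Grignard opening of a 2,2-disubstituted epoxide takes place at the unsubstituted CH2 carbon (SN2), so the C10 centre is carried over untouched from 1 while one equivalent of 2 is spent on the hydroxyl group.

Step 2
Reactants: 3 (R)-2-methylpent-4-ene-1,2-diol
Product: 5 (R)-2-(tert-butyldimethylsilyloxy)-2-methyl-1-(triethylsilyloxy)pent-4-ene, via mono-TES ether 4 (not isolated)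
Conditions: Et3SiOTf (1.0 equiv), 2,6-lutidine, CH2Cl2, −78 °C; then t-BuMe2SiOTf (1.5 equiv), −78 to 0 °C
Reagents that add atoms: triethylsilyl triflate, CC[Si](CC)(CC)OS(=O)(=O)C(F)(F)F; tert-butyldimethylsilyl triflate, CC(C)(C)[Si](C)(C)OS(=O)(=O)C(F)(F)F
Why: Silyl ether formation with a silyl triflate is far faster at the primary than at the tertiary hydroxyl at −78 °C, so the two oxygens can be capped differently in one flask, a labile primary triethylsilyl ether and a robust tertiary tert-butyldimethylsilyl ether.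

Step 3
Reactants: 5 (R)-2-(tert-butyldimethylsilyloxy)-2-methyl-1-(triethylsilyloxy)pent-4-ene
Product: 6 (R)-2-(tert-butyldimethylsilyloxy)-2-methylpent-4-enal
Conditions: (COCl)2, DMSO, CH2Cl2, −78 to −30 °C; Et3N, to 0 °C
Reagents that add atoms: none
Why: Under Swern conditions a primary triethylsilyl ether is attacked at oxygen by the chlorosulfonium salt and oxidised directly to the aldehyde (Swern oxidation with loss of the silyl group), the tertiary silyl ether is inert and the quaternary α-carbon cannot epimerise.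

Step 4
Reactants: 6 (R)-2-(tert-butyldimethylsilyloxy)-2-methylpent-4-enal
Product: 7 (R)-3-(tert-butyldimethylsilyloxy)-3-methylhex-5-en-1-yne
Conditions: dimethyl (1-diazo-2-oxopropyl)phosphonate, K2CO3, MeOH, 0 °C to rt
Reagents that add atoms: dimethyl (1-diazo-2-oxopropyl)phosphonate, COP(=O)(OC)C(=[N+]=[N-])C(C)=O
Why: Seyferth–Gilbert homologation in its Ohira–Bestmann form converts the non-enolisable aldehyde into the terminal alkyne (C1 and C2) under carbonate conditions that the silyl ether tolerates.

Step 5
Reactants: 7 (R)-3-(tert-butyldimethylsilyloxy)-3-methylhex-5-en-1-yne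
Product: 8 (R)-3-(tert-butyldimethylsilyloxy)-3-methylpent-4-ynal
Conditions: O3, CH2Cl2/MeOH, −78 °C, to the first blue tinge; then PPh3, to rt
Reagents that add atoms: ozone, [O-][O+]=O
Why: Ozonolysis is much faster for the terminal alkene than for the alkyne, so titration to the end point and reductive work-up should give the C8 aldehyde with the alkyne intact.

Step 6
Reactants: 9 (S)-4-benzyloxazolidin-2-one; 10 isovaleryl chloride
Product: 11 (S)-4-benzyl-3-(3-methylbutanoyl)oxazolidin-2-one
Conditions: n-BuLi, THF, −78 °C; then 10, −78 to 0 °C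
Reagents that add atoms: none
Why: N-Acylation of the lithiated oxazolidinone with the acid chloride is the standard entry to the imide.

Step 7
Reactants: 11 (S)-4-benzyl-3-(3-methylbutanoyl)oxazolidin-2-one; 8 (R)-3-(tert-butyldimethylsilyloxy)-3-methylpent-4-ynal
Product: 13 (S)-4-benzyl-3-[(2S,3R,5R)-5-(tert-butyldimethylsilyloxy)-3-hydroxy-2-isopropyl-5-methylhept-6-ynoyl]oxazolidin-2-one, via boron enolate 12 (not isolated)
Conditions: Bu2BOTf, i-Pr2NEt, CH2Cl2, 0 °C; 8, −78 to 0 °C; pH 7 buffer, MeOH, H2O2, 0 °C
Reagents that add atoms: none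
Why: Evans syn-aldol, in which the dibutylboron Z-enolate reacts through a Zimmerman–Traxler chair with one enolate face shielded by the benzyl group of the (S)-auxiliary, which gives the (2S,3R) adduct, that is C7 and C8 in the syn relationship and absolute sense of the target, the remote C10 centre having little influence.

Step 8
Reactants: 13 the aldol adduct
Product: 14 (S)-4-benzyl-3-[(2S,3R,5R)-5-(tert-butyldimethylsilyloxy)-2-isopropyl-5-methyl-3-(triethylsilyloxy)hept-6-ynoyl]oxazolidin-2-one
Conditions: Et3SiOTf, 2,6-lutidine, CH2Cl2, −78 to 0 °C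
Reagents that add atoms: triethylsilyl triflate, CC[Si](CC)(CC)OS(=O)(=O)C(F)(F)F
Why: Silyl ether formation with triflate and 2,6-lutidine covers the hindered aldol hydroxyl without retro-aldol cleavage, and triethylsilyl is chosen so that O8 can later be freed while the tertiary silyl ether on O10 stays.

Step 9
Reactants: 14 the silylated imide
Product: 15 (2R,3R,5R)-5-(tert-butyldimethylsilyloxy)-2-isopropyl-5-methyl-3-(triethylsilyloxy)hept-6-yn-1-ol
Conditions: LiBH4, MeOH (1 equiv), THF, 0 °C
Reagents that add atoms: none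
Why: Reductive cleavage of the auxiliary, in which LiBH4 attacks the exocyclic imide carbonyl and releases the primary alcohol (C6) and the recoverable oxazolidinone without touching silyl ethers or alkyne.

Step 10
Reactants: 15 the primary alcohol
Product: 16 (2S,3R,5R)-5-(tert-butyldimethylsilyloxy)-2-isopropyl-5-methyl-3-(triethylsilyloxy)hept-6-ynal
Conditions: Dess–Martin periodinane, NaHCO3, CH2Cl2, 0 °C to rt
Reagents that add atoms: none
Why: Dess–Martin oxidation gives the α-branched aldehyde under buffered conditions that should not epimerise C7.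

Step 11
Reactants: 16 the aldehyde; 17 ethynylmagnesium bromide
Product: 18 (4R,5R,7R)-7-(tert-butyldimethylsilyloxy)-4-isopropyl-7-methyl-5-(triethylsilyloxy)nona-1,8-diyn-3-ol (both C3 epimers)
Conditions: 17 (3 equiv), THF, −78 °C, slow addition of 16, to 0 °C; aq. NH4Cl
Reagents that add atoms: none
Why: Grignard addition of the aldehyde to an excess of the alkynyl reagent at low temperature gives the propargylic alcohols, and the configuration of the new carbinol is irrelevant because this carbon becomes the sp2 allene carbon C6.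

Step 12
Reactants: 18 the propargylic alcohols
Product: 21 (4R,5R,7R)-7-(tert-butyldimethylsilyloxy)-4-isopropyl-7-methyl-5-(triethylsilyloxy)nona-1,2-dien-8-yne, via sulfonylhydrazine 19 (not isolated), via propargylic diazene 20 (not isolated)
Conditions: PPh3, diethyl azodicarboxylate, 2-nitrobenzenesulfonylhydrazide, THF, −15 °C, then rt
Reagents that add atoms: none
Why: Mitsunobu displacement of the propargylic hydroxyl by the sulfonylhydrazide, loss of sulfinic acid and retro-ene fragmentation of the propargylic diazene with loss of N2 give the terminal allene, and both carbinol epimers converge on the same allene.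

Step 13
Reactants: 21 the allene-yne (guaiane numbering: C2H≡C1–C10(Me)(OSi)–C9H2–C8H(OSi)–C7H(i-Pr)–C6H=C5=C4H2)
Product: 22 10β-(tert-butyldimethylsilyloxy)-8α-(triethylsilyloxy)-15-nor-7αH-guaia-1,5-dien-3-one
Conditions: [Rh(CO)2Cl]2 (5 mol %), CO (1 atm), toluene (0.02 M), 90 °C
Reagents that add atoms: carbon monoxide, [C-]#[O+]
Why: Oxidative cyclisation of monovalent rhodium with the alkyne and the distal C4=C5 bond of the allene gives a rhodacyclopentene in which C1–C5 is formed, CO then inserts into a Rh–C bond and reductive elimination closes the cyclopentenone by forming C2–C3 and C3–C4. The closest known reaction type is the rhodium-catalysed allenic Pauson–Khand cyclocarbonylation of allene-ynes with a four-atom tether, which gives 4-alkylidenecyclopent-2-enones fused to seven-membered rings. The seven-membered ring (C1, C5 to C10) closes in the metallacycle-forming step, exo with respect to the reacting distal double bond so that the proximal C5=C6 bond ends inside the ring, and the five-membered ring (C1 to C5) closes as a [2+2+1] assembly of alkyne, CO and the distal allene bond. No stereocentre is created, and C7, C8 and C10 are spectators with no epimerisable position involved. The selectivity needed is reaction at the distal and not the proximal allene bond (seven- against six-membered ring), which [Rh(CO)2Cl]2 under CO secures for allenes whatever their substitution, and the unsubstituted allene terminus leaves no β-hydrogen for a competing Alder-ene path. The quaternary C10 next to the alkyne and the substituents on C7 and C8 favour the folded chain and hinder intermolecular alkyne coupling, which dilution holds back further.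

Step 14
Reactants: 22 the bis-silyl dienone
Product: 23 10β-(tert-butyldimethylsilyloxy)-8α-hydroxy-15-nor-7αH-guaia-1,5-dien-3-one
Conditions: PPTS (0.2 equiv), MeOH/CH2Cl2, 0 °C
Reagents that add atoms: none
Why: Acid-catalysed methanolysis (selective desilylation) removes the secondary triethylsilyl ether far faster than the tertiary tert-butyldimethylsilyl ether, which unmasks O8–H as the directing group for the next step while O10 stays blocked.

Step 15
Reactants: 23 the C8 alcohol
Product: 24 10β-(tert-butyldimethylsilyloxy)-8α-hydroxy-15-nor-5αH,7αH-guai-1-en-3-one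
Conditions: [Ir(cod)(PCy3)(py)]PF6 (5 mol %), H2 (1 atm), CH2Cl2, 0 °C to rt, stopped after one equivalent of H2
Reagents that add atoms: none
Why: Hydroxyl-directed hydrogenation, in which the free 8α-hydroxyl binds iridium and delivers H2 to the α face of the homoallylic, more reactive γ,δ-bond C5=C6 (the face opposite the allylic β-isopropyl group), so H5 is set α, while the silylated O10 cannot steer the catalyst to the β face and the hindered enone bond C1=C2 is left.

Step 16
Reactants: 24 the enone
Product: 26 10β-(tert-butyldimethylsilyloxy)-8α-hydroxy-5αH,7αH-guai-1-en-3-one (C4 epimers), via dilithium dienolate 25 (not isolated)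
Conditions: LiN(i-Pr)2 (2.1 equiv), THF, −78 °C; MeI (1.5 equiv), −78 to −40 °C; aq. NH4Cl
Reagents that add atoms: iodomethane, CI
Why: Enolate alkylation, in which kinetic deprotonation of the cyclopent-2-enone can occur only at the α′ carbon C4 because C2 is vinylic, so C-methylation of the cross-conjugated lithium enolate places C15 on C4 without a regiochemical alternative, and the new C4 centre is of no consequence.

Step 17
Reactants: 26 the 4-methyl enone
Product: 27 8α,10β-dihydroxy-5αH,7αH-guai-1-en-3-one (C4 epimers)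
Conditions: HF (48 % aq.), MeCN, 0 °C to rt
Reagents that add atoms: none
Why: Desilylation with aqueous HF cleaves the tertiary silyl ether and frees the allylic 10β-hydroxyl under conditions too mild to enolise the enone towards C5.

Step 18
Reactants: 27 the enone diol
Product: 28 8α,10β-dihydroxy-1βH,5αH,7αH-guaian-3-one (C4 epimers)
Conditions: [Ir(cod)(PCy3)(py)]PF6 (10 mol %), H2 (1 atm), CH2Cl2, rt
Reagents that add atoms: none
Why: Hydroxyl-directed hydrogenation, in which the allylic tertiary 10β-hydroxyl delivers H2 to the β face of C1=C2 against the steric preference for the α face, so H1 is set β and trans to H5.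

Step 19
Reactants: 28 the trans-fused ketone
Product: 29 3,8α,10β-tris(trimethylsilyloxy)-1βH,5αH,7αH-guai-3-ene
Conditions: Me3SiCl, NaI, Et3N, MeCN, rt
Reagents that add atoms: chlorotrimethylsilane, C[Si](C)(C)Cl
Why: Silyl enol ether formation under equilibrating conditions (Me3SiI made in the flask, amine base) should favour the more substituted C3=C4 isomer over the C2=C3 isomer, both hydroxyls are silylated at the same time, and C1 and C5 are β to the carbonyl and cannot epimerise.

Step 20
Reactants: 29 the silyl enol ether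
Product: 31 8α,10β-bis(trimethylsilyloxy)-1βH,5αH,7αH-guai-3-en-3-yl trifluoromethanesulfonate, via lithium enolate 30 (not isolated)
Conditions: MeLi, THF, 0 °C; then N-(5-chloropyridin-2-yl)bis(trifluoromethanesulfonyl)imide, −78 to 0 °C
Reagents that add atoms: N-(5-chloropyridin-2-yl)bis(trifluoromethanesulfonyl)imide, FC(F)(F)S(=O)(=O)N(c1ccc(Cl)cn1)S(=O)(=O)C(F)(F)F
Why: Enol triflate formation, in which methyllithium cleaves the silyl enol ether regiospecifically to the lithium enolate and the triflimide sulfonylates it on oxygen, fixing the double bond at C3=C4.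

Step 21
Reactants: 31 the enol triflate
Product: 33 1βH,5αH,7αH-guai-3-ene-8α,10β-diol, via bis-TMS alkene 32 (not isolated)
Conditions: Pd(OAc)2 (5 mol %), PPh3, HCO2H, Bu3N, DMF, 60 °C; then TBAF, THF, 0 °C
Reagents that add atoms: none
Why: Palladium-catalysed formate reduction of the enol triflate (hydride transfer from formate to the alkenylpalladium intermediate) replaces the triflate by hydrogen, and fluoride then removes both trimethylsilyl ethers.

Step 22
Reactants: 34 4-hydroxybenzoic acid
Product: 36 4-(tert-butyldimethylsilyloxy)benzoic acid, via silyl ester 35 (not isolated)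
Conditions: t-BuMe2SiCl (2.2 equiv), imidazole, DMF, rt; then AcOH/THF/H2O, rt
Reagents that add atoms: tert-butyldimethylsilyl chloride, CC(C)(C)[Si](C)(C)Cl
Why: Silyl ether formation on both acidic groups followed by mild hydrolysis of the labile silyl ester leaves only the phenol protected.

Step 23
Reactants: 33 the alkene diol; 36 4-(tert-butyldimethylsilyloxy)benzoic acid
Product: 38 10β-hydroxy-1βH,5αH,7αH-guai-3-en-8α-yl 4-(tert-butyldimethylsilyloxy)benzoate, via mixed anhydride 37 (not isolated)
Conditions: 36, 2,4,6-trichlorobenzoyl chloride, Et3N, THF, rt; then 33, DMAP, toluene, rt to 40 °C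
Reagents that add atoms: none
Why: Yamaguchi esterification, in which the mixed anhydride acylates the secondary 8α-hydroxyl under DMAP catalysis while the tertiary O10–H is too hindered to react.

Step 24
Reactants: 38 the ester
Product: 39 3β,4β-epoxy-10β-hydroxy-1βH,5αH,7αH-guaian-8α-yl 4-(tert-butyldimethylsilyloxy)benzoate
Conditions: 3-chloroperoxybenzoic acid, NaHCO3, CH2Cl2, 0 °C
Reagents that add atoms: 3-chloroperoxybenzoic acid, OOC(=O)c1cccc(Cl)c1
Why: Prilezhaev epoxidation of the only electron-rich alkene, in which the β face is expected to be preferred because the C10 hydroxyl sits on the β side of the C1–C2 edge and can hydrogen-bond the peracid while C14 and the axial H5 screen the α face, so the oxygen should arrive syn to H1.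

Step 25
Reactants: 39 the silylated epoxy ester
Product: 40 3β,4β-epoxy-10β-hydroxy-1βH,5αH,7αH-guaian-8α-yl 4-hydroxybenzoate (target)
Conditions: TBAF, AcOH, THF, 0 °C
Reagents that add atoms: none
Why: Desilylation with buffered fluoride cleaves the aryl silyl ether within minutes and should leave the ester and the epoxide untouched.

**Compound list**

1 | (S)-2-methylglycidol | OC[C@@]1(C)CO1 | starting material
2 | vinylmagnesium bromide | C=C[Mg]Br | starting material
3 | (R)-2-methylpent-4-ene-1,2-diol | OC[C@](C)(O)CC=C | intermediate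
4 | (R)-2-methyl-1-(triethylsilyloxy)pent-4-en-2-ol (not isolated) | CC[Si](CC)(CC)OC[C@](C)(O)CC=C | intermediate
5 | (R)-2-(tert-butyldimethylsilyloxy)-2-methyl-1-(triethylsilyloxy)pent-4-ene | CC[Si](CC)(CC)OC[C@](C)(O[Si](C)(C)C(C)(C)C)CC=C | intermediate
6 | (R)-2-(tert-butyldimethylsilyloxy)-2-methylpent-4-enal | O=C[C@](C)(O[Si](C)(C)C(C)(C)C)CC=C | intermediate
7 | (R)-3-(tert-butyldimethylsilyloxy)-3-methylhex-5-en-1-yne | C#C[C@](C)(O[Si](C)(C)C(C)(C)C)CC=C | intermediate
8 | (R)-3-(tert-butyldimethylsilyloxy)-3-methylpent-4-ynal | C#C[C@](C)(O[Si](C)(C)C(C)(C)C)CC=O | intermediate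
9 | (S)-4-benzyloxazolidin-2-one | O=C1N[C@@H](Cc2ccccc2)CO1 | starting material
10 | isovaleryl chloride | CC(C)CC(Cl)=O | starting material
11 | (S)-4-benzyl-3-(3-methylbutanoyl)oxazolidin-2-one | CC(C)CC(=O)N1[C@@H](Cc2ccccc2)COC1=O | intermediate
12 | dibutylboron Z-enolate of 11 (not isolated) | CC(C)/C=C(\OB(CCCC)CCCC)N1[C@@H](Cc2ccccc2)COC1=O | intermediate
13 | (S)-4-benzyl-3-[(2S,3R,5R)-5-(tert-butyldimethylsilyloxy)-3-hydroxy-2-isopropyl-5-methylhept-6-ynoyl]oxazolidin-2-one | C#C[C@](C)(O[Si](C)(C)C(C)(C)C)C[C@@H](O)[C@H](C(C)C)C(=O)N1[C@@H](Cc2ccccc2)COC1=O | intermediate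
14 | (S)-4-benzyl-3-[(2S,3R,5R)-5-(tert-butyldimethylsilyloxy)-2-isopropyl-5-methyl-3-(triethylsilyloxy)hept-6-ynoyl]oxazolidin-2-one | C#C[C@](C)(O[Si](C)(C)C(C)(C)C)C[C@@H](O[Si](CC)(CC)CC)[C@H](C(C)C)C(=O)N1[C@@H](Cc2ccccc2)COC1=O | intermediate
15 | (2R,3R,5R)-5-(tert-butyldimethylsilyloxy)-2-isopropyl-5-methyl-3-(triethylsilyloxy)hept-6-yn-1-ol | C#C[C@](C)(O[Si](C)(C)C(C)(C)C)C[C@@H](O[Si](CC)(CC)CC)[C@H](C(C)C)CO | intermediate
16 | (2S,3R,5R)-5-(tert-butyldimethylsilyloxy)-2-isopropyl-5-methyl-3-(triethylsilyloxy)hept-6-ynal | C#C[C@](C)(O[Si](C)(C)C(C)(C)C)C[C@@H](O[Si](CC)(CC)CC)[C@H](C(C)C)C=O | intermediate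
17 | ethynylmagnesium bromide | C#C[Mg]Br | starting material
18 | (4R,5R,7R)-7-(tert-butyldimethylsilyloxy)-4-isopropyl-7-methyl-5-(triethylsilyloxy)nona-1,8-diyn-3-ol (C3 epimers) | C#C[C@](C)(O[Si](C)(C)C(C)(C)C)C[C@@H](O[Si](CC)(CC)CC)[C@H](C(C)C)C(O)C#C | intermediate
19 | N-alkyl-N-(2-nitrobenzenesulfonyl)hydrazine from 18 (not isolated) | C#C[C@](C)(O[Si](C)(C)C(C)(C)C)C[C@@H](O[Si](CC)(CC)CC)[C@H](C(C)C)C(C#C)N(N)S(=O)(=O)c1ccccc1[N+](=O)[O-] | intermediate
20 | propargylic monoalkyl diazene (not isolated) | C#C[C@](C)(O[Si](C)(C)C(C)(C)C)C[C@@H](O[Si](CC)(CC)CC)[C@H](C(C)C)C(C#C)N=N | intermediate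
21 | (4R,5R,7R)-7-(tert-butyldimethylsilyloxy)-4-isopropyl-7-methyl-5-(triethylsilyloxy)nona-1,2-dien-8-yne | C#C[C@](C)(O[Si](C)(C)C(C)(C)C)C[C@@H](O[Si](CC)(CC)CC)[C@H](C(C)C)C=C=C | intermediate
22 | 10β-(tert-butyldimethylsilyloxy)-8α-(triethylsilyloxy)-15-nor-7αH-guaia-1,5-dien-3-one | CC(C)[C@@H]1C=C2CC(=O)C=C2[C@](C)(O[Si](C)(C)C(C)(C)C)C[C@H]1O[Si](CC)(CC)CC | intermediate
23 | 10β-(tert-butyldimethylsilyloxy)-8α-hydroxy-15-nor-7αH-guaia-1,5-dien-3-one | CC(C)[C@@H]1C=C2CC(=O)C=C2[C@](C)(O[Si](C)(C)C(C)(C)C)C[C@H]1O | intermediate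
24 | 10β-(tert-butyldimethylsilyloxy)-8α-hydroxy-15-nor-5αH,7αH-guai-1-en-3-one | CC(C)[C@@H]1C[C@H]2C(=CC(=O)C2)[C@](C)(O[Si](C)(C)C(C)(C)C)C[C@H]1O | intermediate
25 | dilithium O8-alkoxide C3=C4 dienolate of 24 (not isolated) | CC(C)[C@@H]1C[C@H]2C(=CC(O[Li])=C2)[C@](C)(O[Si](C)(C)C(C)(C)C)C[C@H]1O[Li] | intermediate
26 | 10β-(tert-butyldimethylsilyloxy)-8α-hydroxy-5αH,7αH-guai-1-en-3-one (C4 epimers) | CC(C)[C@@H]1C[C@H]2C(=CC(=O)C2C)[C@](C)(O[Si](C)(C)C(C)(C)C)C[C@H]1O | intermediate
27 | 8α,10β-dihydroxy-5αH,7αH-guai-1-en-3-one (C4 epimers) | CC(C)[C@@H]1C[C@H]2C(=CC(=O)C2C)[C@](C)(O)C[C@H]1O | intermediate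
28 | 8α,10β-dihydroxy-1βH,5αH,7αH-guaian-3-one (C4 epimers) | CC(C)[C@@H]1C[C@H]2[C@@H](CC(=O)C2C)[C@](C)(O)C[C@H]1O | intermediate
29 | 3,8α,10β-tris(trimethylsilyloxy)-1βH,5αH,7αH-guai-3-ene | CC(C)[C@@H]1C[C@H]2[C@@H](CC(O[Si](C)(C)C)=C2C)[C@](C)(O[Si](C)(C)C)C[C@H]1O[Si](C)(C)C | intermediate
30 | lithium C3=C4 enolate (not isolated) | CC(C)[C@@H]1C[C@H]2[C@@H](CC(O[Li])=C2C)[C@](C)(O[Si](C)(C)C)C[C@H]1O[Si](C)(C)C | intermediate
31 | 8α,10β-bis(trimethylsilyloxy)-1βH,5αH,7αH-guai-3-en-3-yl trifluoromethanesulfonate | CC(C)[C@@H]1C[C@H]2[C@@H](CC(OS(=O)(=O)C(F)(F)F)=C2C)[C@](C)(O[Si](C)(C)C)C[C@H]1O[Si](C)(C)C | intermediate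
32 | 8α,10β-bis(trimethylsilyloxy)-1βH,5αH,7αH-guai-3-ene (not isolated) | CC(C)[C@@H]1C[C@H]2[C@@H](CC=C2C)[C@](C)(O[Si](C)(C)C)C[C@H]1O[Si](C)(C)C | intermediate
33 | 1βH,5αH,7αH-guai-3-ene-8α,10β-diol | CC(C)[C@@H]1C[C@H]2[C@@H](CC=C2C)[C@](C)(O)C[C@H]1O | intermediate
34 | 4-hydroxybenzoic acid | OC(=O)c1ccc(O)cc1 | starting material
35 | tert-butyldimethylsilyl 4-(tert-butyldimethylsilyloxy)benzoate (not isolated) | CC(C)(C)[Si](C)(C)OC(=O)c1ccc(O[Si](C)(C)C(C)(C)C)cc1 | intermediate
36 | 4-(tert-butyldimethylsilyloxy)benzoic acid | OC(=O)c1ccc(O[Si](C)(C)C(C)(C)C)cc1 | intermediate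
37 | 4-(tert-butyldimethylsilyloxy)benzoic 2,4,6-trichlorobenzoic anhydride (not isolated) | O=C(OC(=O)c1c(Cl)cc(Cl)cc1Cl)c1ccc(O[Si](C)(C)C(C)(C)C)cc1 | intermediate
38 | 10β-hydroxy-1βH,5αH,7αH-guai-3-en-8α-yl 4-(tert-butyldimethylsilyloxy)benzoate | CC(C)[C@@H]1C[C@H]2[C@@H](CC=C2C)[C@](C)(O)C[C@H]1OC(=O)c1ccc(O[Si](C)(C)C(C)(C)C)cc1 | intermediate
39 | 3β,4β-epoxy-10β-hydroxy-1βH,5αH,7αH-guaian-8α-yl 4-(tert-butyldimethylsilyloxy)benzoate | CC(C)[C@@H]1C[C@H]2[C@@H](C[C@H]3O[C@]32C)[C@](C)(O)C[C@H]1OC(=O)c1ccc(O[Si](C)(C)C(C)(C)C)cc1 | intermediate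
40 | 3β,4β-epoxy-10β-hydroxy-1βH,5αH,7αH-guaian-8α-yl 4-hydroxybenzoate (CNP0225095.2) | CC(C)[C@@H]1C[C@H]2[C@@H](C[C@H]3O[C@]32C)[C@](C)(O)C[C@H]1OC(=O)c1ccc(O)cc1 | target

**Step count and risks**

Total step count: 25. Longest linear sequence: 23 steps (steps 1 to 5, 7 to 21 and 23 to 25).

The three steps most likely to fail:

1. Step 13. The terminal alkyne may be consumed by rhodium-mediated oligomerisation, or the metallacycle may form too slowly for the seven-membered ring, so that conversion stalls. The fallback caps the alkyne. Starting from 21, LiN(SiMe3)2 and then Me3SiCl (THF, −78 °C) should give (4R,5R,7R)-7-(tert-butyldimethylsilyloxy)-4-isopropyl-7-methyl-5-(triethylsilyloxy)-9-(trimethylsilyl)nona-1,2-dien-8-yne F1. Silyl-capped alkynes are the most widely used alkyne partners in this cyclocarbonylation, and the same [Rh(CO)2Cl]2/CO conditions should give the 2-(trimethylsilyl) analogue of 22, F2. TBAF/AcOH (THF, 0 °C) then removes the silyl group next to the carbonyl together with the secondary triethylsilyl ether while the tertiary silyl ether stays, which brings the route back at 23.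

2. Step 18. The hindered enone may reduce slowly, and hydrogen that adds without guidance from O10–H comes from the more open α face and gives the cis-fused ketone. The fallback is a dissolving-metal reduction. Starting from 27, Li in NH3/THF at −78 °C with t-BuOH reduces the enone to its radical anion. C1 is then protonated towards the more stable trans-fused arrangement (the 10β-hydroxyl can serve as the internal proton donor on the β face), giving the trilithium enolate dialkoxide F3. Quenching with NH4Cl returns the route at 28.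

3. Step 24. The peracid may attack the α face, the side away from the allylic C5–C6 bond, and give the epimeric epoxide. The fallback reverses the facial outcome through a bromohydrin. Starting from 38, N-bromosuccinimide in aqueous THF forms the bromonium ion on the face an electrophile prefers, and water opens it at the tertiary C4 from the other face, giving 3α-bromo-4β,10β-dihydroxy-1βH,5αH,7αH-guaian-8α-yl 4-(tert-butyldimethylsilyloxy)benzoate F4. KOt-Bu (THF, 0 °C) then closes the C4 alkoxide onto C3 with inversion, which gives the β-epoxide and returns the route at 39.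

Further compounds
F1 | step 13 | (4R,5R,7R)-7-(tert-butyldimethylsilyloxy)-4-isopropyl-7-methyl-5-(triethylsilyloxy)-9-(trimethylsilyl)nona-1,2-dien-8-yne | C[Si](C)(C)C#C[C@](C)(O[Si](C)(C)C(C)(C)C)C[C@@H](O[Si](CC)(CC)CC)[C@H](C(C)C)C=C=C
F2 | step 13 | 10β-(tert-butyldimethylsilyloxy)-8α-(triethylsilyloxy)-2-(trimethylsilyl)-15-nor-7αH-guaia-1,5-dien-3-one | CC(C)[C@@H]1C=C2CC(=O)C([Si](C)(C)C)=C2[C@](C)(O[Si](C)(C)C(C)(C)C)C[C@H]1O[Si](CC)(CC)CC
F3 | step 18 | trilithium C2=C3 enolate 8,10-dialkoxide of 28 | CC(C)[C@@H]1C[C@H]2[C@@H](C=C(O[Li])C2C)[C@](C)(O[Li])C[C@H]1O[Li]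
F4 | step 24 | 3α-bromo-4β,10β-dihydroxy-1βH,5αH,7αH-guaian-8α-yl 4-(tert-butyldimethylsilyloxy)benzoate | CC(C)[C@@H]1C[C@H]2[C@@H](C[C@H](Br)[C@@]2(C)O)[C@](C)(O)C[C@H]1OC(=O)c1ccc(O[Si](C)(C)C(C)(C)C)cc1
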